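**Retrosynthetic overview**

1. Last disconnection: one hydrogenolysis unveils both phenols of the flavan part (benzyl ether on ring A, benzyl carbonate on ring B).
2. Key disconnection: the bond from C4 of the pyran ring to the free ring carbon of lauroylphloroglucinol, together with C4–C4a. C4 is traced back to the acetal carbon of an acyclic (S)-β-aryloxy acetal, so one acid-mediated operation closes ring C, joins the two halves and sets C4 trans to the C2 aryl group.
3. Enabling feature: C4 is a diarylmethine carbon at the aldehyde oxidation level. It is bonded to C4a of ring A (para to the C7 oxygen and, through C8a, ortho to O1) and to a phloroglucinol carbon lying between two C–OH carbons; a cation at C4 is therefore doubly oxygen-stabilised, and the two free CH positions of lauroylphloroglucinol are equivalent.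
4. The C2 stereocentre comes from a catalytic asymmetric allylboration of a 4-oxygenated benzaldehyde followed by Mitsunobu inversion with 3-(benzyloxy)phenol; ozonolysis of the allyl group supplies the acetal carbon. Ring B carries an electron-poor carbonate so that the C2–O bond does not ionise.
5. Ring order: rings A, B and the phloroglucinol ring are bought; ring C is the only ring built, and it closes in the key step.

Key step: step 6

Remark: the (R)-phosphoric acid is taken to deliver the allyl group to the Re face of the aldehyde (R alcohol), as the chair transition-state model for this catalyst class predicts; if the sense were opposite, the (S)-catalyst would be used and nothing else changes.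

**Route**

Step 1
Reactants: 1 4-hydroxybenzaldehyde
Product: 2 benzyl 4-formylphenyl carbonate
Conditions: BnOCOCl, Et3N, DMAP (cat.), CH2Cl2, 0 °C
Reagents that add atoms: benzyl chloroformate, O=C(Cl)OCc1ccccc1
Why: O-acylation of the phenoxide by the chloroformate should be clean because the aldehyde is inert to it, and the carbonate makes ring B electron-poor for the later steps while remaining removable by hydrogenolysis.

Step 2
Reactants: 2 benzyl 4-formylphenyl carbonate; 3 allylboronic acid pinacol ester
Product: 4 benzyl 4-[(1R)-1-hydroxybut-3-en-1-yl]phenyl carbonate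
Conditions: (R)-TRIP [(R)-3,3'-bis(2,4,6-triisopropylphenyl)-1,1'-binaphthyl-2,2'-diyl hydrogen phosphate] (5 mol %), toluene, −30 °C; aqueous work-up
Reagents that add atoms: none
Why: Chiral phosphoric acid-catalysed allylboration of an aryl aldehyde through a closed chair transition state (Re-face delivery) should set the carbinol centre as R, and the neutral conditions spare the aryl carbonate.

Step 3
Reactants: 4 benzyl 4-[(1R)-1-hydroxybut-3-en-1-yl]phenyl carbonate; 5 3-(benzyloxy)phenol
Product: 6 benzyl 4-{(1S)-1-[3-(benzyloxy)phenoxy]but-3-en-1-yl}phenyl carbonate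
Conditions: PPh3, DIAD, toluene, 0 °C → rt
Reagents that add atoms: none
Why: Mitsunobu etherification, in which the phenol displaces the alkoxyphosphonium ion by SN2 with inversion (R to S); the carbonate-bearing aryl group disfavours the competing ionisation that would erode the ee.

Step 4
Reactants: 6 benzyl 4-{(1S)-1-[3-(benzyloxy)phenoxy]but-3-en-1-yl}phenyl carbonate
Product: 8 benzyl 4-{(1S)-1-[3-(benzyloxy)phenoxy]-3,3-dimethoxypropyl}phenyl carbonate, via aldehyde 7 (not isolated)
Conditions: O3, CH2Cl2/MeOH, −78 °C (Sudan Red 7B end-point); Me2S, −78 °C → rt; then HC(OMe)3, PPTS (cat.), rt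
Reagents that add atoms: ozone, [O-][O+]=O (carbonyl oxygen of 7); trimethyl orthoformate, COC(OC)OC (the two methoxy groups of 8)
Why: Ozonolysis of the terminal alkene, which is far more reactive towards ozone than the aryl ethers, gives the aldehyde after reductive work-up, and immediate acetalisation under mild acid should outrun loss of the β-aryloxy group; the stereocentre is not involved.

Step 5
Reactants: 9 phloroglucinol; 10 dodecanoyl chloride
Product: 11 1-(2,4,6-trihydroxyphenyl)dodecan-1-one (lauroylphloroglucinol)
Conditions: AlCl3, PhNO2/CH2Cl2, rt → 50 °C; aqueous HCl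
Reagents that add atoms: none
Why: Friedel–Crafts C-acylation of phloroglucinol should stop after one acyl group because the aryl ketone deactivates the ring, and the product keeps two equivalent free ring CH positions.

Step 6
Reactants: 8 benzyl 4-{(1S)-1-[3-(benzyloxy)phenoxy]-3,3-dimethoxypropyl}phenyl carbonate; 11 1-(2,4,6-trihydroxyphenyl)dodecan-1-one
Product: 14 benzyl 4-[(2S,4R)-7-(benzyloxy)-4-(3-dodecanoyl-2,4,6-trihydroxyphenyl)chroman-2-yl]phenyl carbonate, via 4-methoxyflavan 12 (not isolated), via flavan-4-yl cation 13 (not isolated)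
Conditions: BF3·OEt2 (0.3 equiv), CH2Cl2, −60 °C, 30 min; then 11 (1.5 equiv) in Et2O, −60 → 0 °C; aqueous NaHCO3
Reagents that add atoms: none
Why: Proposed new method: the acid ionises the dimethyl acetal of 8 to an O-methyl oxocarbenium ion, which the tethered 3-(benzyloxy)phenoxy ring attacks at its carbon para to the benzyloxy group (6-exo-trig with respect to the C=O+ bond, an intramolecular Friedel–Crafts alkylation that forms C4–C4a and closes ring C) to give 4-methoxyflavan 12, whose methoxy group ionises in turn to cation 13, stabilised by O1 through C8a and by the C7 oxygen in the para position; 11, whose two free ring carbons are equivalent, then forms the C4–aryl bond by Friedel–Crafts alkylation. The closest known reaction types are the acid-mediated cyclisation of 3-aryloxypropanal derivatives to chroman-4-yl ethers, the arylation of flavan-4-ols and their ethers by phloroglucinols, and the twofold arylation of aldehydes and acetals by electron-rich arenes (triarylmethane synthesis); their merger on a β-aryloxy acetal is the new element. The new C4 stereocentre is set by the C2 centre: in the sofa-shaped cation the 2-aryl group is equatorial and the nucleophile enters on the axial trajectory that leads directly to the half-chair with a pseudoaxial 4-aryl group free of peri strain with H5, which is the face trans to the 2-aryl group (2S,4R). Regioselective ring closure (C7 and not C5 oxygenation) is needed and should be secured because the alternative site lies between two oxygen substituents; the order of the two arylations is secured by adding 11 only after the acetal has cyclised at low temperature; and C2 should keep its configuration because C3 stays sp3 and the electron-poor carbonate on ring B disfavours ionisation of the C2–O1 bond.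

Step 7
Reactants: 14 benzyl 4-[(2S,4R)-7-(benzyloxy)-4-(3-dodecanoyl-2,4,6-trihydroxyphenyl)chroman-2-yl]phenyl carbonate
Product: 15 (+)-myristinin A
Conditions: H2 (1 atm), 10% Pd/C, EtOAc/MeOH, rt
Reagents that add atoms: none
Why: Hydrogenolysis over Pd/C should cleave the benzyl ether and the benzyl carbonate (which then loses CO2) in one operation, while the hydrogen-bonded aryl ketone, the C2–O1 bond and both stereocentres are expected to survive a short reaction at 1 atm.

**Compound list**

1 | 4-hydroxybenzaldehyde | O=Cc1ccc(O)cc1 | starting material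
2 | benzyl 4-formylphenyl carbonate | O=Cc1ccc(OC(=O)OCc2ccccc2)cc1 | intermediate
3 | allylboronic acid pinacol ester (2-allyl-4,4,5,5-tetramethyl-1,3,2-dioxaborolane) | C=CCB1OC(C)(C)C(C)(C)O1 | starting material
4 | benzyl 4-[(1R)-1-hydroxybut-3-en-1-yl]phenyl carbonate | C=CC[C@@H](O)c1ccc(OC(=O)OCc2ccccc2)cc1 | intermediate
5 | 3-(benzyloxy)phenol | Oc1cccc(OCc2ccccc2)c1 | starting material
6 | benzyl 4-{(1S)-1-[3-(benzyloxy)phenoxy]but-3-en-1-yl}phenyl carbonate | C=CC[C@H](Oc1cccc(OCc2ccccc2)c1)c1ccc(OC(=O)OCc2ccccc2)cc1 | intermediate
7 | benzyl 4-{(1S)-1-[3-(benzyloxy)phenoxy]-3-oxopropyl}phenyl carbonate (aldehyde, not isolated) | O=CC[C@H](Oc1cccc(OCc2ccccc2)c1)c1ccc(OC(=O)OCc2ccccc2)cc1 | intermediate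
8 | benzyl 4-{(1S)-1-[3-(benzyloxy)phenoxy]-3,3-dimethoxypropyl}phenyl carbonate | COC(OC)C[C@H](Oc1cccc(OCc2ccccc2)c1)c1ccc(OC(=O)OCc2ccccc2)cc1 | intermediate
9 | phloroglucinol (benzene-1,3,5-triol) | Oc1cc(O)cc(O)c1 | starting material
10 | dodecanoyl chloride | CCCCCCCCCCCC(=O)Cl | starting material
11 | 1-(2,4,6-trihydroxyphenyl)dodecan-1-one | CCCCCCCCCCCC(=O)c1c(O)cc(O)cc1O | intermediate
12 | benzyl 4-[(2S)-7-(benzyloxy)-4-methoxychroman-2-yl]phenyl carbonate (both C4 epimers, not isolated) | COC1C[C@@H](c2ccc(OC(=O)OCc3ccccc3)cc2)Oc2cc(OCc3ccccc3)ccc21 | intermediate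
13 | (2S)-7-(benzyloxy)-2-{4-[(benzyloxycarbonyl)oxy]phenyl}chroman-4-ylium (not isolated) | [CH+]1C[C@@H](c2ccc(OC(=O)OCc3ccccc3)cc2)Oc2cc(OCc3ccccc3)ccc21 | intermediate
14 | benzyl 4-[(2S,4R)-7-(benzyloxy)-4-(3-dodecanoyl-2,4,6-trihydroxyphenyl)chroman-2-yl]phenyl carbonate | CCCCCCCCCCCC(=O)c1c(O)cc(O)c([C@@H]2C[C@@H](c3ccc(OC(=O)OCc4ccccc4)cc3)Oc3cc(OCc4ccccc4)ccc32)c1O | intermediate
15 | (+)-myristinin A, 1-{2,4,6-trihydroxy-3-[(2S,4R)-7-hydroxy-2-(4-hydroxyphenyl)chroman-4-yl]phenyl}dodecan-1-one | CCCCCCCCCCCC(=O)c1c(O)cc(O)c([C@@H]2C[C@@H](c3ccc(O)cc3)Oc3cc(O)ccc32)c1O | target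

**Step count**

Total: 7 steps. Longest linear sequence: 6 steps (steps 1, 2, 3, 4, 6, 7).

**Steps most likely to fail**

Step 6. What may go wrong: a second molecule of 11 may intercept the open-chain oxocarbenium ion before ring closure; cation 13 may lose a proton to give a flav-3-ene that racemises by ring opening; or ring closure may occur ortho instead of para to the benzyloxy group. The fallback uses known chemistry only, sets out from 6 and comes back at 14. Ozonolysis of 6 with PPh3 work-up gives aldehyde 7, which is oxidised at once (NaClO2, NaH2PO4, 2-methyl-2-butene, t-BuOH/H2O) to the propanoic acid F1. Cyclodehydration through the mixed trifluoroacetic anhydride ((CF3CO)2O, CH2Cl2, 0 °C; intramolecular Friedel–Crafts acylation para to the benzyloxy group) should give the (2S)-flavanone F2. NaBH4 (THF/MeOH, −20 °C) should give the 2,4-cis-flavan-4-ol F3. The classical BF3·OEt2-mediated Friedel–Crafts coupling of F3 with 11 (CH2Cl2/Et2O, −40 → 0 °C) then passes through the same cation 13 and should give 14 with the same trans selectivity.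

Step 3. What may go wrong: the alkoxyphosphonium ion may partly ionise at the benzylic carbon (loss of ee), or eliminate to the 1-aryl-1,3-diene. The fallback sets out from 2 and 5 and comes back at 8; it creates the C2–O stereocentre by catalyst control instead of transferring it by inversion. Wittig olefination of 2 with (triphenylphosphoranylidene)acetaldehyde gives the (E)-enal F4; Luche reduction (NaBH4, CeCl3·7H2O) gives the cinnamyl alcohol F5; methyl chloroformate/pyridine gives the methyl carbonate F6. Iridium-catalysed asymmetric allylic etherification with the lithium aryloxide of 5 ([Ir(cod)Cl]2, BINOL-derived phosphoramidite ligand of the enantiomeric series that gives the S product, THF, rt) should give the branched allyl aryl ether F7. Hydroboration–oxidation (9-BBN; NaBO3·4H2O) gives the primary alcohol F8, Dess–Martin oxidation gives aldehyde 7, and acetalisation as in step 4 gives 8.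

Step 4. What may go wrong: ozone may oxidise the electron-rich resorcinol diether ring or the benzyl groups, and the aldehyde may lose the aryloxide by β-elimination before it is acetalised. The fallback sets out from 4 and comes back at 8; it moves the oxidative cleavage ahead of the etherification, so that neither the electron-rich ring nor a β-leaving group is present. Ozonolysis of 4 (O3, CH2Cl2/MeOH, −78 °C; Me2S) gives the hydroxy aldehyde F9, which is acetalised in the same flask (HC(OMe)3, PPTS) to the hydroxy acetal F10. Mitsunobu etherification of F10 with 5 (PPh3, DIAD, toluene) then gives 8 with inversion.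

**Further compounds**

F1 | step 6 | (3S)-3-[3-(benzyloxy)phenoxy]-3-{4-[(benzyloxycarbonyl)oxy]phenyl}propanoic acid | OC(=O)C[C@H](Oc1cccc(OCc2ccccc2)c1)c1ccc(OC(=O)OCc2ccccc2)cc1
F2 | step 6 | benzyl 4-[(2S)-7-(benzyloxy)-4-oxochroman-2-yl]phenyl carbonate | O=C1C[C@@H](c2ccc(OC(=O)OCc3ccccc3)cc2)Oc2cc(OCc3ccccc3)ccc21
F3 | step 6 | benzyl 4-[(2S,4S)-7-(benzyloxy)-4-hydroxychroman-2-yl]phenyl carbonate | O[C@H]1C[C@@H](c2ccc(OC(=O)OCc3ccccc3)cc2)Oc2cc(OCc3ccccc3)ccc21
F4 | step 3 | benzyl 4-[(E)-3-oxoprop-1-en-1-yl]phenyl carbonate | O=C/C=C/c1ccc(OC(=O)OCc2ccccc2)cc1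
F5 | step 3 | benzyl 4-[(E)-3-hydroxyprop-1-en-1-yl]phenyl carbonate | OC/C=C/c1ccc(OC(=O)OCc2ccccc2)cc1
F6 | step 3 | benzyl 4-{(E)-3-[(methoxycarbonyl)oxy]prop-1-en-1-yl}phenyl carbonate | COC(=O)OC/C=C/c1ccc(OC(=O)OCc2ccccc2)cc1
F7 | step 3 | benzyl 4-{(1S)-1-[3-(benzyloxy)phenoxy]prop-2-en-1-yl}phenyl carbonate | C=C[C@H](Oc1cccc(OCc2ccccc2)c1)c1ccc(OC(=O)OCc2ccccc2)cc1
F8 | step 3 | benzyl 4-{(1S)-1-[3-(benzyloxy)phenoxy]-3-hydroxypropyl}phenyl carbonate | OCC[C@H](Oc1cccc(OCc2ccccc2)c1)c1ccc(OC(=O)OCc2ccccc2)cc1
F9 | step 4 | benzyl 4-[(1R)-1-hydroxy-3-oxopropyl]phenyl carbonate | O=CC[C@@H](O)c1ccc(OC(=O)OCc2ccccc2)cc1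
F10 | step 4 | benzyl 4-[(1R)-1-hydroxy-3,3-dimethoxypropyl]phenyl carbonate | COC(OC)C[C@@H](O)c1ccc(OC(=O)OCc2ccccc2)cc1
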